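The number I worked from was 12.7%, the catalyst load of teal: catalyst charge as a fraction of substrate charge.

| flask | substrate | capture agent | free catalyst | remark | time |
|---|---|---|---|---|---|
| dusk | 0.011 M | 0.55 mM | 0.81 mM | run made earlier |  |
| autumn | 0.011 M | 0.55 mM | 2.9 mM | run made earlier |  |
| summer | 0.013 M | 0.55 mM | 1.9 mM | run made earlier |  |
| teal | 0.015 M | 0.550 mM | 1.9 mM |  | 10 min |
| blue | 0.011 M | 0.550 mM | 1.9 mM |  | 10 min |
| grey | 0.015 M | 0.550 mM | 0.60 mM |  | 10 min |
| green | 0.011 M | 0.550 mM | 0.60 mM |  | 10 min |

| run | time / min | product / % | substrate / % |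
|---|---|---|---|
| dusk | 1.00 | 42 | 51 |
| dusk | 2.00 | 55 | 40 |
| dusk | 3.00 | 64 | 30 |
| dusk | 4.00 | 68 | 26 |
| dusk | 5.00 | 69 | 22 |
| dusk | 6.00 | 76 | 17 |
| dusk | 8.00 | 80 | 10 |
| autumn | 1.00 | 61 | 8 |
| autumn | 2.00 | 75 | 1 |
| autumn | 3.00 | 75 | 2 |
| autumn | 4.00 | 78 | 2 |
| autumn | 5.00 | 77 | 0 |
| autumn | 6.00 | 76 | 0 |
| autumn | 8.00 | 76 | 0 |
| summer | 1.33 | 67 | 23 |
| summer | 3.00 | 85 | 3 |
| summer | 4.00 | 85 | 3 |
| summer | 6.00 | 87 | 0 |
| summer | 8.00 | 84 | 1 |

(scatter of a reading: 2 percentage points)

- all flasks from highest to lowest amount of product, in percent of the substrate charged, at 10 min (teal / blue / grey / green)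
- the amount of product, in percent of the substrate charged of the flask you put first, at 10 min
- the amount of product, in percent of the substrate charged of the flask you put last, at 10 min

- the numbers in the tables scatter by 2 percentage points (one standard deviation)
- a reading or a percentage of product counts all its forms, free or not

The summer run, with load 14.6%, levelled off 14.8% short of its charge, so I read the shortfall as 1.01 loads. My rule for these four flasks was therefore product = conversion minus that many loads.

| Flask | Load | Product if finished |
|---|---|---|
| teal | 12.7% | 87.2% |
| blue | 17.3% | 82.5% |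
| grey | 4.00% | 96.0% |
| green | 5.45% | 94.5% |

Teal and blue I took as finished, because summer, at the same catalyst charge, was down to 3% substrate by 3.00 min, earlier than the asked time. Grey and green I expected to stop short: their capture agent is 91.7% of the catalyst charge, and dusk, at 67.9%, still held 10% substrate at 8.00 min.

For these two I solved both ends. If the rate follows substrate (pseudo-first-order), both convert the same fraction and grey leads by the load difference, 1.5 percentage points. If the rate does not depend on substrate (zero order), both convert the same amount, and green's conversion is 1.36 times grey's. I took the real pair to lie between these ends, and green needed a conversion lead of 1.5 points to pass grey, so I put green above grey.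

The forecast gave teal > blue > grey > green, with 87.5% on top and 67% at the bottom, calling the lower pair “nearly tied, with grey slightly ahead because its loss fraction is smaller”. On that pair we differed.

The flasks gave teal > blue > green > grey, from 88.8% in teal to 68.4% in grey, with blue at 84.8% and green at 71.9%.

    capture agent + catalyst intermediate B → trapped intermediate (k = 28.0 L mol⁻¹ s⁻¹)
    catalyst intermediate A → catalyst intermediate B (k = 2.20 s⁻¹)
    catalyst intermediate B ⇌ free catalyst + product (K = 0.00120 M, k = 0.520 s⁻¹)
    crystals ⇌ product, rate k4*(cs4 - [product]) while solid is left; crystals form when [product] > cs4 (solubility = 6.00 mM, k = 1.90 s⁻¹)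
    substrate + free catalyst ⇌ catalyst intermediate A (K = 34.0 L mol⁻¹, k = 1300 L mol⁻¹ s⁻¹)

In teal, catalyst intermediate B gave product while capture agent fell to 0.00630% of its charge by 5.00 min, and half of that step's turnover up to the asked time was done by 0.597 min. At 10.0 min teal's catalyst stood 28.9% as trapped intermediate, 59.2% as catalyst intermediate B and 11.8% free; the first two times its load come to 11.2%, and the flask lacked 11.2%. By 10.0 min grey had converted 72.3% and green 77.2%, a factor of 1.07. Teal's neighbour with 0.0037 M substrate has load 51.4% and held 28.9% of its catalyst as trapped intermediate, 46.5% as catalyst intermediate B and 24.6% free; the first two times its load leave 61.2%, and its product stood at 61.3%.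

The data were computed for an exercise.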